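- Pool Sunday's readings before taking a ratio from them: the first reading of right-handed product is 2.2 %, against a scatter of 1 percentage point.

- Sunday's: left-handed substrate 0.50 M; right-handed substrate 0.50 M; partner 2 M; free catalyst 5 mM; racemization catalyst 6 mM; impurity 0.73 mM; the very flask that is asked about, followed so far
- flask: left-handed substrate 0.50 M; partner 2.00 M; free catalyst 5.0 mM; racemization catalyst 6.0 mM; impurity 0.73 mM; right-handed substrate 0.50 M; time 10 min

Sunday's run (percent of the left-handed substrate and right-handed substrate together charged)

| time / min | left-handed product / % | right-handed product / % |
|---|---|---|
| 0.167 | 6.4 | 2.2 |
| 0.500 | 14.5 | 3.3 |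
| 0.833 | 20.9 | 9.2 |
| 1.33 | 30.1 | 9.2 |
| 2.00 | 38.7 | 12.3 |
| 2.50 | 40.8 | 15.0 |
| 3.00 | 43.9 | 16.5 |

(scatter of a reading: 1 percentage point)

- free catalyst is single-handed; left-handed substrate and right-handed substrate are mirror images of each other, charged as a racemate, each of them at the stated concentration
- what was read earlier has a scatter of 1 percentage point, one standard deviation
- an excess is the difference of the two amounts in percent of their sum
- an excess is below zero if the other one leads

- left-handed product and right-handed product together, in percent of the left-handed substrate and right-handed substrate charged together, at 10 min
- excess of left-handed product over right-handed product in the product at 10 min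
- whether the exchange between left-handed substrate and right-handed substrate keeps pace with the reaction: how far the product's excess at 10 min gets from its value without exchange to its value with instant exchange (above 80 % keeps pace, below 20 % hardly takes part, else lags behind)

- A bench rule for this flask: while both substrates stand level, the product ratio stays at its early value, the selectivity factor. Dividing the sum of the left-handed product readings by the sum of the right-handed ones gives 2.88, the pooled ratio. As an excess, that ratio is 48.5 %.
- The rule meets its border if nothing refills the left-handed substrate. With no refilling, subtraction from the charge puts c(left-handed substrate) at 3.00 min of Sunday's run at 6.10 % of the total and c(right-handed substrate) at 33.5 %. On that supposition new product forms in the ratio 0.524, below one, so the ratio of the accumulated products has to fall late in Sunday's run.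
- In Sunday's readings it shows no such fall: those up to 0.833 min pool to 2.84, and those from 1.33 min on to 2.90. My own reckoning therefore commits to exchange keeping pace and to an excess near 48.5 % at 10 min; it gives no yield.
- The forecast differs: a yield of 86 % (80 % to 94 %), excess 17 % (11 % to 30 %), exchange hardly takes part, reading the run as “the pattern of plain kinetic resolution”.
- The flask gives 81.9 % with an excess of 49.0 %, and exchange keeps pace, 98 % of the way. At 10.0 min the left-handed and right-handed substrates stand level, at 9.02 % and 9.04 %. The pooled ratio splits that yield into 60.8 % left-handed and 21.1 % right-handed product; the flask holds 61.0 % and 20.9 %.

    partner + free catalyst + left-handed substrate → free catalyst + left-handed product (k = 1.42 L² mol⁻² s⁻¹)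
    partner + free catalyst + right-handed substrate → free catalyst + right-handed product (k = 0.480 L² mol⁻² s⁻¹)
    left-handed substrate + racemization catalyst ⇌ right-handed substrate + racemization catalyst, rate k3*[racemization catalyst]*[left-handed substrate] forward; the back reaction follows from the equilibrium constant (k = 31.6 L mol⁻¹ s⁻¹)
    free catalyst ⇌ dormant form (K = 0.524, k = 0.00116 s⁻¹)
    partner → decomposed reagent (k = 0.00166 s⁻¹)
    free catalyst + impurity → spent catalyst (k = 58.2 L mol⁻¹ s⁻¹)

- In the neighbour flask with 0.80 M of partner, the pooled ratio read from Sunday's run again gives an excess of 48.5 %. Computed, that flask reaches 44.3 % with an excess of 49.3 %.

(The readings were generated by integration on assumed constants, and the scatter is random.)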